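**Strategy.** The route rests on the homoallylic relationship between the tertiary bromide carbon C1 and C5 across the C6 methylene (numbering of the target name). C1, C6 and C5 are the cyclopropane of bicyclo[3.1.0]hexan-2-ol 8, whose five-membered ring (C1, C2, C3, C4, C5) already carries the chlorovinyl group. Ionisation at C4 triggers a cyclopropylcarbinyl–homoallyl rearrangement that cleaves the shared C1–C5 bond. In that one operation the cyclopentane becomes the cyclohexene, bromide enters C1 with inversion to set the tertiary C–Br centre trans to the C2 side chain, and a C4=C5 alkene is left for syn bromochlorination through an epoxide.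

Key step: step 7

Remark: C2 of alcohol 8 becomes sp2 in step 7, so both C2 epimers converge; the epimer expected to predominate is drawn. Locants in the step texts follow each compound's own name.

**Step 1**
Reactants: 1 2,3-dimethylcyclopent-2-en-1-one
Product: 2 (R)-2,3-dimethylcyclopent-2-en-1-ol
Conditions: (S)-Me-CBS (10 mol %), BH3·SMe2, THF, −20 °C; MeOH
Reagents that add atoms: none
Why: Corey–Bakshi–Shibata reduction, in which the methyl-substituted alkenyl carbon acts as the large group, so hydride should reach one carbonyl face and set C1 as R, with 1,2-reduction expected for this β,β-disubstituted enone.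

**Step 2**
Reactants: 2 (R)-2,3-dimethylcyclopent-2-en-1-ol
Product: 3 (1S,2R,5R)-1,5-dimethylbicyclo[3.1.0]hexan-2-ol
Conditions: Et2Zn, CH2I2, CH2Cl2, 0 °C → rt
Reagents that add atoms: diiodomethane ICI
Why: Hydroxyl-directed Simmons–Smith (Furukawa) cyclopropanation, in which the zinc alkoxide delivers the methylene to the alkene face that carries the oxygen, so both new quaternary centres follow from the carbinol centre.

**Step 3**
Reactants: 3 (1S,2R,5R)-1,5-dimethylbicyclo[3.1.0]hexan-2-ol
Product: 5 (1S,5S)-1,5-dimethylbicyclo[3.1.0]hex-3-en-2-one, via ketone 4 (not isolated)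
Conditions: IBX (3 equiv), DMSO, 70 °C
Reagents that add atoms: none
Why: IBX oxidation of the alcohol followed by IBX α,β-dehydrogenation of the ketone; only C3 carries α-hydrogens, so a single enone can form, and the carbinol centre that steered step 2 is erased.

**Step 4**
Reactants: 5 (1S,5S)-1,5-dimethylbicyclo[3.1.0]hex-3-en-2-one
Product: 6 (1S,4S,5S)-4-ethenyl-1,5-dimethylbicyclo[3.1.0]hexan-2-one
Conditions: CH2=CHMgBr, CuBr·SMe2 (20 mol %), THF, −78 → −40 °C; aq. NH4Cl
Reagents that add atoms: vinylmagnesium bromide C=C[Mg]Br
Why: Copper-catalysed conjugate addition, in which the vinyl group should enter C4 anti-periplanar to the C5–C6 cyclopropane bond, that is on the face opposite the cyclopropane methylene, setting C4 (S) trans to the three-membered ring.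

**Step 5**
Reactants: 6 (1S,4S,5S)-4-ethenyl-1,5-dimethylbicyclo[3.1.0]hexan-2-one
Product: 7 (1S,4S,5S)-4-[(E)-2-chloroethenyl]-1,5-dimethylbicyclo[3.1.0]hexan-2-one
Conditions: (E)-ClCH=CHCl (8 equiv), Mo monoaryloxide pyrrolide alkylidene (5 mol %), C6H6, 22 °C
Reagents that add atoms: (E)-1,2-dichloroethene Cl/C=C/Cl
Why: Kinetically E-selective molybdenum-catalysed cross-metathesis of the terminal vinyl group with (E)-1,2-dichloroethene should give the (E)-alkenyl chloride and vinyl chloride, the ketone and cyclopropane being spectators.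

**Step 6**
Reactants: 7 (1S,4S,5S)-4-[(E)-2-chloroethenyl]-1,5-dimethylbicyclo[3.1.0]hexan-2-one
Product: 8 (1S,2R,4S,5S)-4-[(E)-2-chloroethenyl]-1,5-dimethylbicyclo[3.1.0]hexan-2-ol
Conditions: NaBH4, MeOH, −20 °C
Reagents that add atoms: none
Why: Borohydride reduction of the cyclopropyl ketone, with hydride expected mainly anti to the cyclopropane to give the 2R alcohol; the alkenyl chloride is inert.

**Step 7**
Reactants: 8 (1S,2R,4S,5S)-4-[(E)-2-chloroethenyl]-1,5-dimethylbicyclo[3.1.0]hexan-2-ol
Product: 10 (4S,5R)-5-bromo-4-[(E)-2-chloroethenyl]-1,5-dimethylcyclohex-1-ene, via mesylate 9 (not isolated)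
Conditions: Ms2O, Et3N, CH2Cl2, −40 °C; then MgBr2·OEt2, −40 → −10 °C
Reagents that add atoms: magnesium bromide (diethyl etherate) Br[Mg]Br
Why: Mesylate 9 ionises to the bicyclo[3.1.0]hex-2-yl (cyclopropylcarbinyl) cation, whose charge is shared with C5 and C6; bromide attacks the tertiary carbon C5 (later C1 of the target) from the side opposite the breaking C1–C5 bond, which turns the cyclopentane into the cyclohexene and leaves the double bond between C1 and C2. The closest known reactions are the Julia-type cyclopropylcarbinyl-to-homoallyl bromide rearrangement and the acid-mediated thujane-to-p-menthane ring expansion (sabinene hydrate to terpinen-4-ol). No ring is closed: the six-membered ring arises by cleavage of the bond shared by the three- and five-membered rings. The one new stereocentre, the tertiary C–Br carbon, is controlled by inversion at the cyclopropane carbon, so its configuration follows from the cyclopropane face (step 2) and its trans relationship to the side chain from step 4. The step needs cleavage of the internal C1–C5 bond and not the external C1–C6 bond, which the methyl-bearing tertiary C5 (against primary C6) secures, and capture instead of elimination, which excess bromide in a chloride-free, non-basic medium at low temperature should favour.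

**Step 8**
Reactants: 10 (4S,5R)-5-bromo-4-[(E)-2-chloroethenyl]-1,5-dimethylcyclohex-1-ene
Product: 11 (1S,3R,4S,6R)-3-bromo-4-[(E)-2-chloroethenyl]-1,3-dimethyl-7-oxabicyclo[4.1.0]heptane
Conditions: mCPBA, NaHCO3, CH2Cl2, 0 °C
Reagents that add atoms: meta-chloroperbenzoic acid OOC(=O)c1cccc(Cl)c1
Why: Prilezhaev epoxidation of the trisubstituted ring alkene (the chloroalkene is deactivated), in which the peracid should approach anti to the axial C5 methyl group and the C4 side chain, that is on the face bearing bromine, setting both epoxide carbons.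

**Step 9**
Reactants: 11 (1S,3R,4S,6R)-3-bromo-4-[(E)-2-chloroethenyl]-1,3-dimethyl-7-oxabicyclo[4.1.0]heptane
Product: 12 (1R,2R,4R,5S)-4-bromo-2-chloro-5-[(E)-2-chloroethenyl]-2,4-dimethylcyclohexan-1-ol
Conditions: HCl (1 M in Et2O), CH2Cl2, −78 → −40 °C
Reagents that add atoms: hydrogen chloride Cl
Why: Acid-mediated Markovnikov opening of the trisubstituted epoxide, in which chloride attacks the tertiary carbon with inversion (trans-diaxial opening) to give the tertiary chloride and the trans secondary alcohol, low temperature limiting hydride shift and elimination.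

**Step 10**
Reactants: 12 (1R,2R,4R,5S)-4-bromo-2-chloro-5-[(E)-2-chloroethenyl]-2,4-dimethylcyclohexan-1-ol
Product: 14 (1R,2S,4S,5R)-1,4-dibromo-5-chloro-2-[(E)-2-chloroethenyl]-1,5-dimethylcyclohexane, via triflate 13 (not isolated)
Conditions: Tf2O, pyridine, CH2Cl2, −78 → −40 °C; then n-Bu4NBr, toluene, −40 → 0 °C
Reagents that add atoms: tetrabutylammonium bromide CCCC[N+](CCCC)(CCCC)CCCC.[Br-]
Why: Triflation and SN2 displacement by bromide with inversion at the secondary carbon should place bromine cis to the vicinal tertiary chloride, a soluble bromide in a non-ionising solvent keeping the substitution bimolecular.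

**Compound list**
1 | 2,3-dimethylcyclopent-2-en-1-one | CC1=C(C)C(=O)CC1 | starting material
2 | (R)-2,3-dimethylcyclopent-2-en-1-ol | CC1=C(C)[C@H](O)CC1 | intermediate
3 | (1S,2R,5R)-1,5-dimethylbicyclo[3.1.0]hexan-2-ol | O[C@@H]1CC[C@]2(C)C[C@]12C | intermediate
4 | (1S,5R)-1,5-dimethylbicyclo[3.1.0]hexan-2-one | O=C1CC[C@]2(C)C[C@]12C | intermediate
5 | (1S,5S)-1,5-dimethylbicyclo[3.1.0]hex-3-en-2-one | O=C1C=C[C@]2(C)C[C@]12C | intermediate
6 | (1S,4S,5S)-4-ethenyl-1,5-dimethylbicyclo[3.1.0]hexan-2-one | O=C1C[C@@H](C=C)[C@]2(C)C[C@]12C | intermediate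
7 | (1S,4S,5S)-4-[(E)-2-chloroethenyl]-1,5-dimethylbicyclo[3.1.0]hexan-2-one | O=C1C[C@@H](/C=C/Cl)[C@]2(C)C[C@]12C | intermediate
8 | (1S,2R,4S,5S)-4-[(E)-2-chloroethenyl]-1,5-dimethylbicyclo[3.1.0]hexan-2-ol | O[C@@H]1C[C@@H](/C=C/Cl)[C@]2(C)C[C@]12C | intermediate
9 | (1S,2R,4S,5S)-4-[(E)-2-chloroethenyl]-1,5-dimethylbicyclo[3.1.0]hexan-2-yl methanesulfonate | CS(=O)(=O)O[C@@H]1C[C@@H](/C=C/Cl)[C@]2(C)C[C@]12C | intermediate
10 | (4S,5R)-5-bromo-4-[(E)-2-chloroethenyl]-1,5-dimethylcyclohex-1-ene | CC1=CC[C@@H](/C=C/Cl)[C@](C)(Br)C1 | intermediate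
11 | (1S,3R,4S,6R)-3-bromo-4-[(E)-2-chloroethenyl]-1,3-dimethyl-7-oxabicyclo[4.1.0]heptane | C[C@]12C[C@@](C)(Br)[C@H](/C=C/Cl)C[C@H]1O2 | intermediate
12 | (1R,2R,4R,5S)-4-bromo-2-chloro-5-[(E)-2-chloroethenyl]-2,4-dimethylcyclohexan-1-ol | C[C@@]1(Cl)C[C@@](C)(Br)[C@H](/C=C/Cl)C[C@H]1O | intermediate
13 | (1R,2R,4R,5S)-4-bromo-2-chloro-5-[(E)-2-chloroethenyl]-2,4-dimethylcyclohexyl trifluoromethanesulfonate | C[C@@]1(Cl)C[C@@](C)(Br)[C@H](/C=C/Cl)C[C@H]1OS(=O)(=O)C(F)(F)F | intermediate
14 | (1R,2S,4S,5R)-1,4-dibromo-5-chloro-2-[(E)-2-chloroethenyl]-1,5-dimethylcyclohexane | C[C@@]1(Cl)C[C@@](C)(Br)[C@H](/C=C/Cl)C[C@@H]1Br | target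

Total step count: 10. Longest linear sequence: 10 steps (from 1).

**Steps most likely to fail**

Step 7. The cation may escape bromide capture: proton loss to dienes, a 1,2-hydride shift from the carbon bearing the side chain into the allylic position, or capture after full ionisation from either face, which would erode the configuration at the C–Br carbon. The fallback sets out from ketone 7 (step 6 is then omitted) and comes back at 10. The cyclopropyl ketone is opened by homoconjugate addition of HBr (HBr/AcOH in CH2Cl2 or TMSBr, −20 °C); bromide attacks the tertiary cyclopropane carbon with inversion while the charge is taken up by the enol, which should give the ring-expanded γ-bromo ketone (2S,4R,5S)-4-bromo-5-[(E)-2-chloroethenyl]-2,4-dimethylcyclohexan-1-one F1 (C2 is epimerisable and is lost in the next step). Tf2O with 2,6-di-tert-butyl-4-methylpyridine should then give the more substituted enol triflate (4R,5S)-4-bromo-5-[(E)-2-chloroethenyl]-2,4-dimethylcyclohex-1-en-1-yl trifluoromethanesulfonate F2, and palladium-catalysed formate reduction (Pd(OAc)2, PPh3, Bu3N, HCO2H, DMF) should give 10.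

Step 10. The vicinal tertiary chlorine, anti-periplanar to the triflate, may participate (chloronium ion), leading to substitution with retention or to halogen transposition, and E2 loss of triflic acid may compete at this neopentyl-like centre. The fallback sets out from alkene 10 and comes back at 14. Anti chloroselenation with PhSeCl under equilibrating conditions (CH2Cl2, −78 °C → rt) should give the Markovnikov adduct [(1R,2R,4R,5S)-4-bromo-2-chloro-5-[(E)-2-chloroethenyl]-2,4-dimethylcyclohexyl](phenyl)selane F3, with chlorine on the tertiary carbon and selenium on the secondary carbon. Bromine then oxidises selenium to the Se(IV) dibromide, which bromide displaces with inversion to give 14; this is the anti-addition and invertive-displacement logic of selenium-based syn-dichlorination.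

Step 8. In the half-chair with axial bromine the peracid may attack from the lower face, syn to the side chain, so that the epoxide forms with the wrong configuration and both later halogens end on the wrong face. The fallback sets out from 10 and comes back at 11. NBS in aqueous acetone forms the bromonium ion on the face the peracid prefers, and water opens it at the tertiary carbon from the other side to give the bromohydrin (1S,2S,4S,5R)-2,5-dibromo-4-[(E)-2-chloroethenyl]-1,5-dimethylcyclohexan-1-ol F4. K2CO3 in MeOH at 0 °C then closes the epoxide by displacement of bromide, which places the oxygen on the face opposite to that of direct epoxidation and should give 11.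

**Further compounds**
F1 | step 7 | (2S,4R,5S)-4-bromo-5-[(E)-2-chloroethenyl]-2,4-dimethylcyclohexan-1-one | C[C@H]1C[C@@](C)(Br)[C@H](/C=C/Cl)CC1=O
F2 | step 7 | (4R,5S)-4-bromo-5-[(E)-2-chloroethenyl]-2,4-dimethylcyclohex-1-en-1-yl trifluoromethanesulfonate | CC1=C(OS(=O)(=O)C(F)(F)F)C[C@@H](/C=C/Cl)[C@](C)(Br)C1
F3 | step 10 | [(1R,2R,4R,5S)-4-bromo-2-chloro-5-[(E)-2-chloroethenyl]-2,4-dimethylcyclohexyl](phenyl)selane | C[C@@]1(Cl)C[C@@](C)(Br)[C@H](/C=C/Cl)C[C@H]1[Se]c1ccccc1
F4 | step 8 | (1S,2S,4S,5R)-2,5-dibromo-4-[(E)-2-chloroethenyl]-1,5-dimethylcyclohexan-1-ol | C[C@]1(O)C[C@@](C)(Br)[C@H](/C=C/Cl)C[C@@H]1Br
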